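(The runs stem from a simulated flask for substances that don't exist; noise was put on by code.)

Start from the end state. The winter run reaches 97.1% product at 8.00 min, so the flask heads for the whole charge as product, and the question is how fast it gets there.

in all of them: enzyme 0.088 mol%

| charge | substrate | remark | time |
|---|---|---|---|
| winter | 0.19 M | run made earlier |  |
| noon | 0.095 M | run made earlier |  |
| Tuesday's | 0.19 M | a closed flask charged with all of it at once and left for 12 min | 12 min |
| Friday's | 0.19 M | a single well-mixed tank run continuously and read at steady state, 12 min in it on average |  |
| Monday's | 0.19 M (fed, over 9.60 min) | all but substrate at the start; substrate goes in evenly over 9.60 min, the run ends at 12 min | 12 min |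

- winter (time / min: product / %): 0.500: 38.0; 1.00: 52.3; 1.50: 64.4; 2.50: 76.5; 4.00: 87.8; 8.00: 97.1
- noon (time / min: product / %): 0.667: 41.6; 1.33: 58.3; 2.00: 69.9; 2.50: 73.5; 3.00: 80.4; 4.00: 87.1

(standard deviation of a reading: 1 percentage point)

- the set-up with the highest amount of product at the outlet or at the end, in percent of the substrate put in ("none" if the first two lie within 2 percentage points) (Tuesday's / Friday's / Monday's / none)
- amount of product at the outlet or at the end, in percent of the substrate put in, Tuesday's
- amount of product at the outlet or at the end, in percent of the substrate put in, Friday's
- amount of product at the outlet or at the end, in percent of the substrate put in, Monday's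

- the stated concentrations are those of everything mixed, before any reaction; amounts are the same in each set-up
- the earlier runs were read with a standard deviation of 1 percentage point
- the feed brings no volume worth counting
- the earlier runs were made in a closed, stirred flask

Read as first order, the winter run gives 0.956 /min over its first 0.500 min, but 0.359 /min between 4.00 min and 8.00 min, so in the winter run the late loss of c(substrate) reads slower than the early one. The later figure, read from two readings with their scatter, is a pseudo-first-order tail constant for a flask holding mostly product. The noon run, with half the substrate at the same loading, reads 87.1% at 4.00 min against 87.8% in the winter run.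

The tail constant times the time allowed is 4.31; this tail number counts the e-foldings of substrate that the time holds.

Tuesday's closed flask continues the winter curve beyond 8.00 min, which gives 99.3% product. Friday's tank, reckoned as first order with the tail constant, leaves a fraction 1/(1+N) of the substrate, which gives 81.2%. In Monday's flask, consumption is taken to keep pace with the feed, so the tank formula applies with the dosing time, and the tail then runs for the remaining time, giving 90.5%. One number was not enough: the same tail number stands behind 99.3%, 81.2% and 90.5%, each through the reckoning of its own vessel. This reckoning puts Tuesday's highest.

The forecast, on “a saturated enzyme with competitive product inhibition”, gave 99.2%, 82.6% and 91.8%, with Tuesday's best. The flasks give 99.2%, 82.3% and 91.5%, and Tuesday's is highest.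

    substrate + enzyme → product + enzyme, rate k1*[substrate]*[enzyme]/(1 + ([substrate]/Km1) + ([product]/Kp1)) (36.0 mM, 6.30 mM, k = 62000 /M/min)

Friday's outlet stands 1.1 percentage points above N/(1+N). The neighbouring flask is Tuesday's with 0.035 mol% of enzyme. Taking the tail number in proportion to the enzyme gives 1.71, which places that flask on the winter curve just past the 87.8% of 4.00 min, at 90.7% product. That flask gives 90.0%, with 9.96% of the substrate left.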